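**Strategy.** Everything rests on the C9–C10 disconnection of ring B (C5–C6–C7–C8–C9–C10, halimane numbering). A hydride-terminated 6-exo Heck cyclisation of a ring-A cyclohexenyl triflate onto a pendant 1,1-disubstituted alkene closes ring B last, creates the quaternary C9 stereocentre, converts the exo-methylene carbon into the C20 methyl group and leaves the C1=C10 double bond exactly where the kinetic enol triflate placed it. The feature exploited is the methyl-bearing quaternary C9 bonded directly to the sp2 ring-fusion carbon C10. The precursor is a monocyclic 2,3,3-trisubstituted cyclohexenyl triflate (C4 and C5 from asymmetric conjugate addition and enolate alkylation) that already carries the whole side chain, with C8 derived from (R)-α-methyl-γ-butyrolactone.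

Key step: step 12

Remark: halimane numbering is used throughout (ring A = C1–C2–C3–C4–C5–C10; ring B = C5–C6–C7–C8–C9–C10; C18 = CO2H and C19 = CH3 on C4; C17 = CH3 on C8; C20 = CH3 on C9; C11–C15 = side chain, C16 = CH3 on C13).
Assumption: compounds 1, 6 and 12 are taken as purchasable; in steps 4 and 9 the catalyst antipode is the one that delivers the stated configuration.

**Step 1**
Reactants: 1 (E)-3-methylpent-2-en-4-yn-1-ol
Product: 2 tert-butyl(dimethyl){[(2E)-3-methylpent-2-en-4-yn-1-yl]oxy}silane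
Conditions: TBSCl, imidazole, DMF, 0 °C to rt
Reagents that add atoms: tert-butyldimethylsilyl chloride, CC(C)(C)[Si](C)(C)Cl
Why: Standard silylation protects the primary allylic oxygen (O15) for the organometallic steps; no stereocentre is formed and the E-alkene is untouched.

**Step 2**
Reactants: 2 tert-butyl(dimethyl){[(2E)-3-methylpent-2-en-4-yn-1-yl]oxy}silane
Product: 3 tert-butyl(dimethyl){[(2E)-3-methylpenta-2,4-dien-1-yl]oxy}silane
Conditions: H2 (1 atm), Lindlar catalyst, quinoline, hexane, rt
Reagents that add atoms: none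
Why: Lindlar semihydrogenation of the terminal alkyne should stop at the vinyl group and leave the trisubstituted E-alkene unchanged.

**Step 3**
Reactants: 3 tert-butyl(dimethyl){[(2E)-3-methylpenta-2,4-dien-1-yl]oxy}silane
Product: 5 tert-butyl{[(2E)-5-iodo-3-methylpent-2-en-1-yl]oxy}dimethylsilane, via alkylzirconocene chloride 4 (not isolated)
Conditions: Cp2Zr(H)Cl, THF, rt; then I2, 0 °C
Reagents that add atoms: iodine, II
Why: Hydrozirconation adds Zr–H across the less hindered monosubstituted alkene of the diene with zirconium at the terminal carbon, and iodinolysis of the C–Zr bond gives the primary homoallylic iodide.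

**Step 4**
Reactants: 6 3-methylidenedihydrofuran-2(3H)-one (α-methylene-γ-butyrolactone)
Product: 7 (3R)-3-methyldihydrofuran-2(3H)-one
Conditions: H2 (100 atm), Ru(OAc)2[(S)-BINAP] (cat.), CH2Cl2, 50 °C
Reagents that add atoms: none
Why: Ru–BINAP asymmetric hydrogenation of the exocyclic α-methylene lactone sets the methyl stereocentre (the future C8) by catalyst control.

**Step 5**
Reactants: 5 tert-butyl{[(2E)-5-iodo-3-methylpent-2-en-1-yl]oxy}dimethylsilane; 7 (3R)-3-methyldihydrofuran-2(3H)-one
Product: 9 (3R,7E)-9-{[tert-butyl(dimethyl)silyl]oxy}-1-hydroxy-3,7-dimethylnon-7-en-4-one (in equilibrium with its lactol), via homoallylic alkyllithium 8 (not isolated)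
Conditions: t-BuLi (2 equiv), Et2O–pentane, −78 °C; then 7, −78 °C; aq NH4Cl
Reagents that add atoms: none
Why: Iodine–lithium exchange gives a primary alkyllithium whose single addition to the lactone stops at the lithium lactolate at −78 °C, so work-up should give the hydroxy ketone with the α-methyl stereocentre untouched.

**Step 6**
Reactants: 9 (3R,7E)-9-{[tert-butyl(dimethyl)silyl]oxy}-1-hydroxy-3,7-dimethylnon-7-en-4-one
Product: 10 (3R,7E)-9-{[tert-butyl(dimethyl)silyl]oxy}-3,7-dimethyl-4-methylidenenon-7-en-1-ol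
Conditions: Ph3PCH3Br, KHMDS (3 equiv each), THF, 0 °C to rt
Reagents that add atoms: methyltriphenylphosphonium bromide, C[P+](c1ccccc1)(c1ccccc1)c1ccccc1.[Br-]
Why: Wittig methylenation of the ketone (through its ring-opened lactolate) installs the 1,1-disubstituted alkene C9=C20, and the C8 stereocentre should be retained if the excess of reactive ylide at low temperature outruns enolisation.

**Step 7**
Reactants: 10 (3R,7E)-9-{[tert-butyl(dimethyl)silyl]oxy}-3,7-dimethyl-4-methylidenenon-7-en-1-ol
Product: 11 tert-butyl{[(2E,7R)-9-iodo-3,7-dimethyl-6-methylidenenon-2-en-1-yl]oxy}dimethylsilane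
Conditions: I2, PPh3, imidazole, CH2Cl2, 0 °C
Reagents that add atoms: iodine, II
Why: Appel iodination converts the primary alcohol into the iodide under neutral conditions that leave both alkenes and the silyl ether intact.

**Step 8**
Reactants: 12 3-oxocyclohex-1-ene-1-carboxylic acid
Product: 13 2-(trimethylsilyl)ethyl 3-oxocyclohex-1-ene-1-carboxylate
Conditions: Me3SiCH2CH2OH, EDC·HCl, DMAP (cat.), CH2Cl2, 0 °C to rt
Reagents that add atoms: 2-(trimethylsilyl)ethanol, C[Si](C)(C)CCO
Why: Steglich-type carbodiimide esterification installs an ester that fluoride can later remove from the hindered C4 carboxyl group together with the silyl ether.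

**Step 9**
Reactants: 13 2-(trimethylsilyl)ethyl 3-oxocyclohex-1-ene-1-carboxylate
Product: 15 2-(trimethylsilyl)ethyl (1S)-1-methyl-3-[(trimethylsilyl)oxy]cyclohex-2-ene-1-carboxylate, via methylzinc enolate 14 (not isolated)
Conditions: Me2Zn, (CuOTf)2·C6H6 (2.5 mol%), chiral bidentate NHC–Ag(I) complex (2.5 mol%), t-BuOMe, −30 °C; then TMSOTf, −78 to 0 °C; non-aqueous work-up
Reagents that add atoms: dimethylzinc, C[Zn]C; trimethylsilyl trifluoromethanesulfonate, C[Si](C)(C)OS(=O)(=O)C(F)(F)F
Why: Copper-catalysed asymmetric conjugate addition of methyl to the ester-bearing β-carbon of the cyclic γ-keto enoate creates the quaternary C4 stereocentre under control of the chiral NHC ligand, and silylation traps the regiodefined C5 enolate.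

**Step 10**
Reactants: 15 2-(trimethylsilyl)ethyl (1S)-1-methyl-3-[(trimethylsilyl)oxy]cyclohex-2-ene-1-carboxylate; 11 tert-butyl{[(2E,7R)-9-iodo-3,7-dimethyl-6-methylidenenon-2-en-1-yl]oxy}dimethylsilane
Product: 17 2-(trimethylsilyl)ethyl (1S,2R)-2-[(3R,7E)-9-{[tert-butyl(dimethyl)silyl]oxy}-3,7-dimethyl-4-methylidenenon-7-en-1-yl]-1-methyl-3-oxocyclohexane-1-carboxylate, via benzyltrimethylammonium enolate 16 (not isolated)
Conditions: anhydrous BnMe3N+F− (1.05 equiv), 4 Å MS, THF, −40 °C to rt
Reagents that add atoms: none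
Why: Fluoride releases the regiodefined enolate, which is C-alkylated (SN2) by the primary iodide before proton transfer; the iodide should enter along the axial trajectory anti to the pseudoaxial ester on C4, placing the C5 substituent trans to the ester and cis to the methyl group.

**Step 11**
Reactants: 17 2-(trimethylsilyl)ethyl (1S,2R)-2-[(3R,7E)-9-{[tert-butyl(dimethyl)silyl]oxy}-3,7-dimethyl-4-methylidenenon-7-en-1-yl]-1-methyl-3-oxocyclohexane-1-carboxylate
Product: 19 2-(trimethylsilyl)ethyl (1S,2R)-2-[(3R,7E)-9-{[tert-butyl(dimethyl)silyl]oxy}-3,7-dimethyl-4-methylidenenon-7-en-1-yl]-1-methyl-3-{[(trifluoromethyl)sulfonyl]oxy}cyclohex-3-ene-1-carboxylate, via potassium enolate 18 (not isolated)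
Conditions: KHMDS, THF, −78 °C; PhNTf2, −78 to 0 °C
Reagents that add atoms: N-phenylbis(trifluoromethanesulfonimide), O=S(=O)(N(c1ccccc1)S(=O)(=O)C(F)(F)F)C(F)(F)F
Why: Kinetic deprotonation by the bulky amide at the unhindered C1 methylene (not at the tertiary C5–H next to the quaternary carbon) followed by O-triflation fixes the double bond at C1=C10 without touching a stereocentre.

**Step 12**
Reactants: 19 2-(trimethylsilyl)ethyl (1S,2R)-2-[(3R,7E)-9-{[tert-butyl(dimethyl)silyl]oxy}-3,7-dimethyl-4-methylidenenon-7-en-1-yl]-1-methyl-3-{[(trifluoromethyl)sulfonyl]oxy}cyclohex-3-ene-1-carboxylate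
Product: 21 2-(trimethylsilyl)ethyl (1S,5S,6R,8aS)-5-[(3E)-5-{[tert-butyl(dimethyl)silyl]oxy}-3-methylpent-3-en-1-yl]-1,5,6-trimethyl-1,2,3,5,6,7,8,8a-octahydronaphthalene-1-carboxylate, via neopentylpalladium(II) formate 20 (not isolated)
Conditions: Pd(OAc)2 (10 mol%), PPh3 (25 mol%), HCO2Na (1.5 equiv), Et4NCl, DMF, 80 °C
Reagents that add atoms: none
Why: Oxidative addition of Pd(0) into the C10–OTf bond gives an alkenylpalladium(II) species that undergoes syn-carbopalladation of the C9=C20 alkene; the resulting neopentyl σ-alkylpalladium 20 has no β-hydrogen and is intercepted by formate, which delivers hydride with loss of CO2 so that C20 becomes the methyl group. The closest known reaction type is the hydride-terminated (reductive) intramolecular Heck cyclisation that builds methyl-bearing quaternary carbons. Ring B (C5–C6–C7–C8–C9–C10) is closed in the 6-exo-trig mode through the C9–C10 bond. The new C9 stereocentre is controlled by C5 and C4: in the chair-like transition state C5–H is axial and the bulky C4 equatorial on the forming ring, the C9=C20 bond is eclipsed with the C10–Pd bond (CH2 equatorial), and the C11 chain therefore becomes axial on the face of H5, whereas attack on the other alkene face would place C11 syn-axial to the quaternary C4. The step needs exo rather than 7-endo insertion (the normal preference for attack at the internal carbon of a 1,1-disubstituted alkene), insertion before hydride capture (sparingly soluble sodium formate keeps the hydride supply low) and hydride capture before any further insertion (the remaining alkenes are trisubstituted). The C1=C10 double bond is fixed by the triflate and should not migrate, because no palladium hydride arises by β-elimination.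

**Step 13**
Reactants: 21 2-(trimethylsilyl)ethyl (1S,5S,6R,8aS)-5-[(3E)-5-{[tert-butyl(dimethyl)silyl]oxy}-3-methylpent-3-en-1-yl]-1,5,6-trimethyl-1,2,3,5,6,7,8,8a-octahydronaphthalene-1-carboxylate
Product: 22 (1S,5S,6R,8aS)-5-[(3E)-5-hydroxy-3-methylpent-3-en-1-yl]-1,5,6-trimethyl-1,2,3,5,6,7,8,8a-octahydronaphthalene-1-carboxylic acid
Conditions: TBAF (5 equiv), THF, rt to 40 °C; aq NH4Cl
Reagents that add atoms: none
Why: Fluoride cleaves the silyl ether and fragments the 2-(trimethylsilyl)ethyl ester at silicon (loss of ethene), so the steric shielding of the C4 carboxyl group does not matter and no stereocentre is touched.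

**Step 14**
Reactants: 22 (1S,5S,6R,8aS)-5-[(3E)-5-hydroxy-3-methylpent-3-en-1-yl]-1,5,6-trimethyl-1,2,3,5,6,7,8,8a-octahydronaphthalene-1-carboxylic acid
Product: 23 (1S,5S,6R,8aS)-1,5,6-trimethyl-5-[(3E)-3-methyl-5-(propanoyloxy)pent-3-en-1-yl]-1,2,3,5,6,7,8,8a-octahydronaphthalene-1-carboxylic acid (CNP0223570.1)
Conditions: (EtCO)2O, pyridine, DMAP (cat.), CH2Cl2, 0 °C to rt; aq NaHCO3 work-up
Reagents that add atoms: propanoic anhydride, CCC(=O)OC(=O)CC
Why: DMAP-catalysed acylation esterifies the primary allylic alcohol, while any mixed anhydride formed at the hindered tertiary carboxyl group should be hydrolysed on aqueous work-up.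

**Compound list**

1 | (E)-3-methylpent-2-en-4-yn-1-ol | OC/C=C(\C)C#C | starting material
2 | tert-butyl(dimethyl){[(2E)-3-methylpent-2-en-4-yn-1-yl]oxy}silane | CC(C)(C)[Si](C)(C)OC/C=C(\C)C#C | intermediate
3 | tert-butyl(dimethyl){[(2E)-3-methylpenta-2,4-dien-1-yl]oxy}silane | CC(C)(C)[Si](C)(C)OC/C=C(\C)C=C | intermediate
4 | chlorobis(cyclopentadienyl)[(3E)-5-{[tert-butyl(dimethyl)silyl]oxy}-3-methylpent-3-en-1-yl]zirconium (not isolated) | CC(C)(C)[Si](C)(C)OC/C=C(\C)CC[Zr](Cl)(C1C=CC=C1)C1C=CC=C1 | intermediate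
5 | tert-butyl{[(2E)-5-iodo-3-methylpent-2-en-1-yl]oxy}dimethylsilane | CC(C)(C)[Si](C)(C)OC/C=C(\C)CCI | intermediate
6 | 3-methylidenedihydrofuran-2(3H)-one | C=C1CCOC1=O | starting material
7 | (3R)-3-methyldihydrofuran-2(3H)-one | C[C@@H]1CCOC1=O | intermediate
8 | [(3E)-5-{[tert-butyl(dimethyl)silyl]oxy}-3-methylpent-3-en-1-yl]lithium (not isolated) | [Li]CC/C(C)=C/CO[Si](C)(C)C(C)(C)C | intermediate
9 | (3R,7E)-9-{[tert-butyl(dimethyl)silyl]oxy}-1-hydroxy-3,7-dimethylnon-7-en-4-one | OCC[C@H](C(=O)CC/C(C)=C/CO[Si](C)(C)C(C)(C)C)C | intermediate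
10 | (3R,7E)-9-{[tert-butyl(dimethyl)silyl]oxy}-3,7-dimethyl-4-methylidenenon-7-en-1-ol | OCC[C@H](C(=C)CC/C(C)=C/CO[Si](C)(C)C(C)(C)C)C | intermediate
11 | tert-butyl{[(2E,7R)-9-iodo-3,7-dimethyl-6-methylidenenon-2-en-1-yl]oxy}dimethylsilane | ICC[C@H](C(=C)CC/C(C)=C/CO[Si](C)(C)C(C)(C)C)C | intermediate
12 | 3-oxocyclohex-1-ene-1-carboxylic acid | O=C1C=C(CCC1)C(=O)O | starting material
13 | 2-(trimethylsilyl)ethyl 3-oxocyclohex-1-ene-1-carboxylate | O=C1C=C(CCC1)C(=O)OCC[Si](C)(C)C | intermediate
14 | methylzinc enolate of 2-(trimethylsilyl)ethyl (1S)-1-methyl-3-oxocyclohexane-1-carboxylate (not isolated) | C[Zn]OC1=C[C@](C)(CCC1)C(=O)OCC[Si](C)(C)C | intermediate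
15 | 2-(trimethylsilyl)ethyl (1S)-1-methyl-3-[(trimethylsilyl)oxy]cyclohex-2-ene-1-carboxylate | C[Si](C)(C)OC1=C[C@](C)(CCC1)C(=O)OCC[Si](C)(C)C | intermediate
16 | benzyltrimethylammonium C5-enolate of 2-(trimethylsilyl)ethyl (1S)-1-methyl-3-oxocyclohexane-1-carboxylate (not isolated) | [O-]C1=C[C@](C)(CCC1)C(=O)OCC[Si](C)(C)C.C[N+](C)(C)Cc1ccccc1 | intermediate
17 | 2-(trimethylsilyl)ethyl (1S,2R)-2-[(3R,7E)-9-{[tert-butyl(dimethyl)silyl]oxy}-3,7-dimethyl-4-methylidenenon-7-en-1-yl]-1-methyl-3-oxocyclohexane-1-carboxylate | O=C1CCC[C@](C)(C(=O)OCC[Si](C)(C)C)[C@H]1CC[C@H](C(=C)CC/C(C)=C/CO[Si](C)(C)C(C)(C)C)C | intermediate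
18 | potassium C1-enolate of ketone 17 (not isolated) | [K+].[O-]C1=CCC[C@](C)(C(=O)OCC[Si](C)(C)C)[C@H]1CC[C@H](C(=C)CC/C(C)=C/CO[Si](C)(C)C(C)(C)C)C | intermediate
19 | 2-(trimethylsilyl)ethyl (1S,2R)-2-[(3R,7E)-9-{[tert-butyl(dimethyl)silyl]oxy}-3,7-dimethyl-4-methylidenenon-7-en-1-yl]-1-methyl-3-{[(trifluoromethyl)sulfonyl]oxy}cyclohex-3-ene-1-carboxylate | O=S(=O)(OC1=CCC[C@](C)(C(=O)OCC[Si](C)(C)C)[C@H]1CC[C@H](C(=C)CC/C(C)=C/CO[Si](C)(C)C(C)(C)C)C)C(F)(F)F | intermediate
20 | neopentylpalladium(II) formate formed by 6-exo carbopalladation, phosphine ligands omitted (not isolated) | CC(C)(C)[Si](C)(C)OC/C=C(\C)CC[C@]1(C[Pd]OC=O)C2=CCC[C@](C)(C(=O)OCC[Si](C)(C)C)[C@H]2CC[C@H]1C | intermediate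
21 | 2-(trimethylsilyl)ethyl (1S,5S,6R,8aS)-5-[(3E)-5-{[tert-butyl(dimethyl)silyl]oxy}-3-methylpent-3-en-1-yl]-1,5,6-trimethyl-1,2,3,5,6,7,8,8a-octahydronaphthalene-1-carboxylate | CC(C)(C)[Si](C)(C)OC/C=C(\C)CC[C@]1(C)C2=CCC[C@](C)(C(=O)OCC[Si](C)(C)C)[C@H]2CC[C@H]1C | intermediate
22 | (1S,5S,6R,8aS)-5-[(3E)-5-hydroxy-3-methylpent-3-en-1-yl]-1,5,6-trimethyl-1,2,3,5,6,7,8,8a-octahydronaphthalene-1-carboxylic acid | OC/C=C(\C)CC[C@]1(C)C2=CCC[C@](C)(C(=O)O)[C@H]2CC[C@H]1C | intermediate
23 | (1S,5S,6R,8aS)-1,5,6-trimethyl-5-[(3E)-3-methyl-5-(propanoyloxy)pent-3-en-1-yl]-1,2,3,5,6,7,8,8a-octahydronaphthalene-1-carboxylic acid | CCC(=O)OC/C=C(\C)CC[C@]1(C)C2=CCC[C@](C)(C(=O)O)[C@H]2CC[C@H]1C | target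

**Step count.** Total: 14 steps. Longest linear sequence: 11 steps (1, 2, 3, 5, 6, 7, 10, 11, 12, 13, 14).

**Steps most likely to fail**

Step 12. Formate may transfer hydride to the alkenylpalladium before the 6-exo insertion (plain loss of the triflate), the neopentylpalladium may insert further into the C13=C14 alkene, or the alkene may be attacked on the wrong face. The fallback sets out from 19 and avoids palladium alkyls and hydride altogether. Pd(PPh3)4-catalysed coupling with (Me3Si)3Al·OEt2 should replace the triflate by silicon and give the alkenylsilane F1. Catalytic Tf2NH in CH2Cl2 at −78 °C should then protonate the 1,1-disubstituted alkene at C20, and the tertiary C9 cation would be captured at C10 by ipso attack on the vinylsilane with loss of the silyl group (vinylsilane-terminated cation–olefin cyclisation). This comes back to the route at 21, with the C1=C10 bond in place.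

Step 10. C-alkylation at the hindered C5 may be slow, so that proton transfer to the product (loss of regiocontrol, polyalkylation), O-alkylation or insufficient facial selectivity at C5 takes over. The fallback sets out from 10 and 15 and replaces the SN2 step by an aldol sequence. Dess–Martin oxidation of 10 should give the aldehyde F2. BF3·OEt2-mediated Mukaiyama aldol addition of 15 to it should give the β-hydroxy ketone F3. Mesylation and DBU elimination should give the 2-alkylidene ketone F4. Conjugate reduction with [(Ph3P)CuH]6 and protonation of the resulting C5 enolate, with base equilibration at C5 if required, comes back to the route at 17.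

Step 6. The basic ylide may enolise the ketone and so scramble the C8 stereocentre. The fallback sets out from 9 and uses a non-basic two-stage Peterson olefination. Addition of Me3SiCH2Li/CeCl3 at −78 °C should give the β-hydroxysilane F5, and KH in THF should then eliminate it to the alkene, which comes back to the route at 10.

**Further compounds**

F1 | step 12 | 2-(trimethylsilyl)ethyl (1S,2R)-2-[(3R,7E)-9-{[tert-butyl(dimethyl)silyl]oxy}-3,7-dimethyl-4-methylidenenon-7-en-1-yl]-1-methyl-3-(trimethylsilyl)cyclohex-3-ene-1-carboxylate | C[Si](C)(C)C1=CCC[C@](C)(C(=O)OCC[Si](C)(C)C)[C@H]1CC[C@H](C(=C)CC/C(C)=C/CO[Si](C)(C)C(C)(C)C)C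
F2 | step 10 | (3R,7E)-9-{[tert-butyl(dimethyl)silyl]oxy}-3,7-dimethyl-4-methylidenenon-7-enal | O=CC[C@H](C(=C)CC/C(C)=C/CO[Si](C)(C)C(C)(C)C)C
F3 | step 10 | 2-(trimethylsilyl)ethyl (1S)-2-[(3R,7E)-9-{[tert-butyl(dimethyl)silyl]oxy}-1-hydroxy-3,7-dimethyl-4-methylidenenon-7-en-1-yl]-1-methyl-3-oxocyclohexane-1-carboxylate (mixture at C5 and the carbinol carbon) | O=C1CCC[C@](C)(C(=O)OCC[Si](C)(C)C)C1C(O)C[C@H](C(=C)CC/C(C)=C/CO[Si](C)(C)C(C)(C)C)C
F4 | step 10 | 2-(trimethylsilyl)ethyl (1S)-2-[(3R,7E)-9-{[tert-butyl(dimethyl)silyl]oxy}-3,7-dimethyl-4-methylidenenon-7-en-1-ylidene]-1-methyl-3-oxocyclohexane-1-carboxylate (enone geometry not fixed) | O=C1CCC[C@](C)(C(=O)OCC[Si](C)(C)C)C1=CC[C@H](C(=C)CC/C(C)=C/CO[Si](C)(C)C(C)(C)C)C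
F5 | step 6 | (3R,7E)-9-{[tert-butyl(dimethyl)silyl]oxy}-3,7-dimethyl-4-[(trimethylsilyl)methyl]non-7-ene-1,4-diol | OCC[C@H](C(O)(C[Si](C)(C)C)CC/C(C)=C/CO[Si](C)(C)C(C)(C)C)C
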